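**Plan**

- Retrosynthesis cuts, in order: the three MOM ethers; the furan O1–C2 bond together with the C7–C(CH3)2 bond of the 1,1-dimethylallyl group (back to an ortho-prenyloxy diarylalkyne); the alkyne C(sp)–C5 bond to the chroman (Sonogashira); and the C2–C3 bond of the chroman.
- Enabling feature: in the dihydropyran ring, C2 is fully substituted and bound to the aryl oxygen O1, and C3–C4 hangs on the ring carbon ortho to O1. C2 can therefore be a tertiary α-aryloxy radical released from an aryloxyisobutyric acid by loss of CO2, with C3/C4 a vinyl group; 6-endo attack places the radical on benzylic C4.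
- Forward, B ring: 5-bromoresorcinol is formylated, mono-MOM protected, O-alkylated with the C(CH3)2CO2Et unit, methylenated and hydrolysed; the radical closure then gives bromochroman 8.
- Forward, A ring and union: alkyne 12 is made in three steps from 2,4,6-trihydroxybenzaldehyde and joined to 8 by Sonogashira coupling. A Claisen shift then sets the quaternary carbon at C7 and frees the phenol that closes the furan ring; MOM removal comes last.
- Stereochemistry (assumption): the target has no stereocentre, since chroman C2 and the allylic quaternary carbon each carry two methyl groups. It is achiral, so "single enantiomer" requires no stereocontrol.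

Key step: step 6

**Step 1**
Reactants: 1 5-bromobenzene-1,3-diol (5-bromoresorcinol)
Product: 3 2-bromo-4,6-dihydroxybenzaldehyde, via aryl iminium chloride 2 (not isolated)
Conditions: POCl3, DMF, MeCN, 0 °C to rt; then H2O, 50 °C
Reagents that add atoms: N,N-dimethylformamide, CN(C)C=O (formyl carbon); water, O (carbonyl oxygen)
Why: Vilsmeier–Haack formylation, in which the chloroiminium ion attacks C4 of the resorcinol (ortho to one hydroxyl, para to the other) rather than the doubly flanked C2, as with resorcinol and orcinol, and hydrolysis of iminium salt 2 releases the aldehyde.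

**Step 2**
Reactants: 3 2-bromo-4,6-dihydroxybenzaldehyde
Product: 4 2-bromo-6-hydroxy-4-(methoxymethoxy)benzaldehyde
Conditions: MOMCl (1.05 equiv), iPr2NEt, CH2Cl2, 0 °C
Reagents that add atoms: chloromethyl methyl ether, COCCl
Why: Selective O-alkylation, because the 6-OH is held in a hydrogen bond to the formyl oxygen and the more acidic, accessible 4-OH should take the single MOM group, as in the mono-protection of 2,4-dihydroxybenzaldehyde.

**Step 3**
Reactants: 4 2-bromo-6-hydroxy-4-(methoxymethoxy)benzaldehyde
Product: 5 ethyl 2-[3-bromo-2-formyl-5-(methoxymethoxy)phenoxy]-2-methylpropanoate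
Conditions: ethyl 2-bromo-2-methylpropanoate (2 equiv), Cs2CO3, DMF, 60 °C
Reagents that add atoms: ethyl 2-bromo-2-methylpropanoate, CCOC(=O)C(C)(C)Br
Why: Williamson-type etherification of the caesium phenoxide with a tertiary α-bromo ester (the fibrate ether synthesis); the product has no α-hydrogen, so it cannot condense onto the neighbouring aldehyde.

**Step 4**
Reactants: 5 ethyl 2-[3-bromo-2-formyl-5-(methoxymethoxy)phenoxy]-2-methylpropanoate
Product: 6 ethyl 2-[3-bromo-2-ethenyl-5-(methoxymethoxy)phenoxy]-2-methylpropanoate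
Conditions: Ph3PCH3Br, KOtBu, THF, 0 °C to rt
Reagents that add atoms: methyltriphenylphosphonium bromide, C[P+](c1ccccc1)(c1ccccc1)c1ccccc1.[Br-]
Why: Wittig methylenation with the non-stabilised ylide is fast on the aldehyde and should leave the hindered tertiary ester, the aryl bromide and the MOM acetal untouched.

**Step 5**
Reactants: 6 ethyl 2-[3-bromo-2-ethenyl-5-(methoxymethoxy)phenoxy]-2-methylpropanoate
Product: 7 2-[3-bromo-2-ethenyl-5-(methoxymethoxy)phenoxy]-2-methylpropanoic acid
Conditions: LiOH·H2O, THF/MeOH/H2O, 40 °C; then 1 M HCl to pH 4, 0 °C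
Reagents that add atoms: lithium hydroxide, [Li+].[OH-]
Why: Saponification of the ethyl ester (acyl–oxygen cleavage) under conditions that styrene, aryl bromide and MOM ether tolerate; brief cold acidification to pH 4 should not cleave the acetal.

**Step 6**
Reactants: 7 2-[3-bromo-2-ethenyl-5-(methoxymethoxy)phenoxy]-2-methylpropanoic acid
Product: 8 5-bromo-7-(methoxymethoxy)-2,2-dimethyl-3,4-dihydro-2H-chromene
Conditions: [Ir(dF(CF3)ppy)2(dtbbpy)]PF6 (1 mol %), 2,4,6-triisopropylbenzenethiol (5 mol %), Cs2CO3 (20 mol %), DMF (0.02 M), 450 nm LEDs, rt, Ar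
Reagents that add atoms: none
Why: Visible-light-excited Ir(III) oxidises the caesium carboxylate of 7, CO2 is lost, and the tertiary α-aryloxy radical at the future C2 adds to the terminal carbon of the ortho vinyl group; the benzylic C4 radical then takes a hydrogen atom from the thiol, whose thiyl radical is reduced by Ir(II) and reprotonated by the next molecule of acid, so the process is redox-neutral and the carboxyl group leaves without a trace. The closest known reaction type is the photoredox decarboxylative Giese-type hydroalkylation of alkenes by α-oxy carboxylic acids with thiol hydrogen-atom-transfer co-catalysis, here run intramolecularly. The dihydropyran ring closes in the 6-endo-trig mode. No stereocentre is formed, because C2 carries two methyl groups and C3 and C4 are methylene groups. The step needs 6-endo over 5-exo closure and ring closure before hydrogen transfer: the bulky nucleophilic tertiary radical should attack the unsubstituted styrene terminus to give a benzylic radical, whereas 5-exo attack would give a primary radical next to a quaternary carbon, and high dilution with a low thiol loading keeps premature hydrogen transfer and intermolecular addition slow. The excited-state potential of the catalyst (about +1.2 V vs SCE) suffices for the carboxylate but not for the alkoxystyrene, and the aryl bromide and MOM acetal are inert to it.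

**Step 7**
Reactants: 9 2,4,6-trihydroxybenzaldehyde
Product: 10 2-hydroxy-4,6-bis(methoxymethoxy)benzaldehyde
Conditions: MOMCl (2.1 equiv), iPr2NEt, CH2Cl2, 0 °C to rt
Reagents that add atoms: chloromethyl methyl ether, COCCl
Why: Selective O-alkylation, in which the 4-OH and one ortho OH react while the last ortho OH stays hydrogen-bonded to the formyl group and is left free.

**Step 8**
Reactants: 10 2-hydroxy-4,6-bis(methoxymethoxy)benzaldehyde
Product: 11 2,4-bis(methoxymethoxy)-6-[(3-methylbut-2-en-1-yl)oxy]benzaldehyde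
Conditions: prenyl bromide, K2CO3, DMF, rt to 40 °C
Reagents that add atoms: 1-bromo-3-methylbut-2-ene, CC(C)=CCBr
Why: Williamson O-allylation of the chelated phenol with a primary allylic bromide gives the aryl prenyl ether needed for the later Claisen shift.

**Step 9**
Reactants: 11 2,4-bis(methoxymethoxy)-6-[(3-methylbut-2-en-1-yl)oxy]benzaldehyde
Product: 12 2-ethynyl-1,5-bis(methoxymethoxy)-3-[(3-methylbut-2-en-1-yl)oxy]benzene
Conditions: dimethyl (1-diazo-2-oxopropyl)phosphonate, K2CO3, MeOH/THF, rt
Reagents that add atoms: dimethyl (1-diazo-2-oxopropyl)phosphonate, CC(=O)C(=[N+]=[N-])P(=O)(OC)OC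
Why: Seyferth–Gilbert homologation with the Ohira–Bestmann reagent converts the aldehyde into the terminal alkyne under mild carbonate/methanol conditions that leave the MOM and prenyl ethers intact.

**Step 10**
Reactants: 8 5-bromo-7-(methoxymethoxy)-2,2-dimethyl-3,4-dihydro-2H-chromene; 12 2-ethynyl-1,5-bis(methoxymethoxy)-3-[(3-methylbut-2-en-1-yl)oxy]benzene
Product: 13 5-{[2,4-bis(methoxymethoxy)-6-[(3-methylbut-2-en-1-yl)oxy]phenyl]ethynyl}-7-(methoxymethoxy)-2,2-dimethyl-3,4-dihydro-2H-chromene
Conditions: PdCl2(MeCN)2 (3 mol %), XPhos (9 mol %), Cs2CO3, MeCN, 80 °C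
Reagents that add atoms: none
Why: Copper-free Sonogashira coupling with a bulky electron-rich phosphine should handle the ortho-substituted aryl bromide and avoid oxidative dimerisation of the electron-rich alkyne.

**Step 11**
Reactants: 13 5-{[2,4-bis(methoxymethoxy)-6-[(3-methylbut-2-en-1-yl)oxy]phenyl]ethynyl}-7-(methoxymethoxy)-2,2-dimethyl-3,4-dihydro-2H-chromene
Product: 15 4,6-bis(methoxymethoxy)-2-[7-(methoxymethoxy)-2,2-dimethyl-3,4-dihydro-2H-chromen-5-yl]-7-(2-methylbut-3-en-2-yl)-1-benzofuran, via o-alkynylphenol 14 (not isolated)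
Conditions: PhNEt2, 190 °C (sealed tube, Ar); then cool, DMF, Cs2CO3, 80 °C
Reagents that add atoms: none
Why: Aromatic Claisen rearrangement ([3,3]) moves the prenyl group with allylic inversion to the only free ortho carbon (creating the quaternary benzylic carbon at the future C7) and unmasks phenol 14, whose caesium phenoxide then adds 5-endo-dig across the alkyne (base-mediated cycloisomerisation of an o-alkynylphenol) to close the furan ring; no stereocentre is formed.

**Step 12**
Reactants: 15 4,6-bis(methoxymethoxy)-2-[7-(methoxymethoxy)-2,2-dimethyl-3,4-dihydro-2H-chromen-5-yl]-7-(2-methylbut-3-en-2-yl)-1-benzofuran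
Product: 16 2-(7-hydroxy-2,2-dimethyl-3,4-dihydro-2H-chromen-5-yl)-7-(2-methylbut-3-en-2-yl)-1-benzofuran-4,6-diol
Conditions: HCl (cat.), MeOH/THF, 40 °C; NaHCO3 quench
Reagents that add atoms: none
Why: Acid-catalysed acetal exchange in methanol should cleave the three aryl MOM ethers under conditions mild enough for the benzofuran, the chroman ether and the 1,1-dimethylallyl group.

**Compound list**

1 | 5-bromobenzene-1,3-diol | Oc1cc(O)cc(Br)c1 | starting material
2 | [(2-bromo-4,6-dihydroxyphenyl)methylidene]dimethylammonium chloride | C[N+](C)=Cc1c(O)cc(O)cc1Br.[Cl-] | intermediate (not isolated)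
3 | 2-bromo-4,6-dihydroxybenzaldehyde | O=Cc1c(O)cc(O)cc1Br | intermediate
4 | 2-bromo-6-hydroxy-4-(methoxymethoxy)benzaldehyde | COCOc1cc(O)c(C=O)c(Br)c1 | intermediate
5 | ethyl 2-[3-bromo-2-formyl-5-(methoxymethoxy)phenoxy]-2-methylpropanoate | CCOC(=O)C(C)(C)Oc1cc(OCOC)cc(Br)c1C=O | intermediate
6 | ethyl 2-[3-bromo-2-ethenyl-5-(methoxymethoxy)phenoxy]-2-methylpropanoate | CCOC(=O)C(C)(C)Oc1cc(OCOC)cc(Br)c1C=C | intermediate
7 | 2-[3-bromo-2-ethenyl-5-(methoxymethoxy)phenoxy]-2-methylpropanoic acid | OC(=O)C(C)(C)Oc1cc(OCOC)cc(Br)c1C=C | intermediate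
8 | 5-bromo-7-(methoxymethoxy)-2,2-dimethyl-3,4-dihydro-2H-chromene | COCOc1cc(Br)c2CCC(C)(C)Oc2c1 | intermediate
9 | 2,4,6-trihydroxybenzaldehyde | O=Cc1c(O)cc(O)cc1O | starting material
10 | 2-hydroxy-4,6-bis(methoxymethoxy)benzaldehyde | COCOc1cc(O)c(C=O)c(OCOC)c1 | intermediate
11 | 2,4-bis(methoxymethoxy)-6-[(3-methylbut-2-en-1-yl)oxy]benzaldehyde | COCOc1cc(OCC=C(C)C)c(C=O)c(OCOC)c1 | intermediate
12 | 2-ethynyl-1,5-bis(methoxymethoxy)-3-[(3-methylbut-2-en-1-yl)oxy]benzene | C#Cc1c(OCOC)cc(OCOC)cc1OCC=C(C)C | intermediate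
13 | 5-{[2,4-bis(methoxymethoxy)-6-[(3-methylbut-2-en-1-yl)oxy]phenyl]ethynyl}-7-(methoxymethoxy)-2,2-dimethyl-3,4-dihydro-2H-chromene | CC(C)=CCOc1cc(OCOC)cc(OCOC)c1C#Cc1cc(OCOC)cc2OC(C)(C)CCc12 | intermediate
14 | 2-{[7-(methoxymethoxy)-2,2-dimethyl-3,4-dihydro-2H-chromen-5-yl]ethynyl}-3,5-bis(methoxymethoxy)-6-(2-methylbut-3-en-2-yl)phenol | C=CC(C)(C)c1c(OCOC)cc(OCOC)c(C#Cc2cc(OCOC)cc3OC(C)(C)CCc23)c1O | intermediate (not isolated)
15 | 4,6-bis(methoxymethoxy)-2-[7-(methoxymethoxy)-2,2-dimethyl-3,4-dihydro-2H-chromen-5-yl]-7-(2-methylbut-3-en-2-yl)-1-benzofuran | C=CC(C)(C)c1c(OCOC)cc(OCOC)c2cc(-c3cc(OCOC)cc4OC(C)(C)CCc34)oc12 | intermediate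
16 | 2-(7-hydroxy-2,2-dimethyl-3,4-dihydro-2H-chromen-5-yl)-7-(2-methylbut-3-en-2-yl)-1-benzofuran-4,6-diol | C=CC(C)(C)c1c(O)cc(O)c2cc(-c3cc(O)cc4c3CCC(C)(C)O4)oc12 | target

**Step count**

Total steps: 12. Longest linear sequence: 9 (steps 1–6, 10, 11, 12).

**Steps most likely to fail**

Step 6. The tertiary radical may take a hydrogen atom before it cyclises (plain hydrodecarboxylation), may close 5-exo, or may add to the styrene of a second molecule. The fallback sets out from 4 and returns at 8, and forms O1–C2 instead of C2–C3. Addition of 2-methylprop-1-enylmagnesium bromide (excess, THF, 0 °C) to the aldehyde of 4 should give the racemic allylic alcohol 3-bromo-2-(1-hydroxy-3-methylbut-2-en-1-yl)-5-(methoxymethoxy)phenol F1. Warming F1 in toluene with a trace of PPTS should dehydrate it to an ortho-quinone methide that closes by oxa-6π electrocyclisation to 5-bromo-7-(methoxymethoxy)-2,2-dimethyl-2H-chromene F2. Diimide (TsNHNH2, NaOAc, aqueous DME, reflux) should then saturate C3=C4 without touching the aryl bromide, giving 8.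

Step 11. At 190 °C the prenyl group may be lost as isoprene or may migrate onward to the para position after attack at the alkyne-bearing carbon, and the hindered phenoxide may add only sluggishly to the electron-rich alkyne. The fallback sets out from 11 (and uses 8) and returns at 15; it builds the furan first and makes the C2–aryl bond by cross-coupling. Chelation-assisted Claisen rearrangement of 11 (Eu(fod)3, CHCl3, 60 °C) should give 2-hydroxy-4,6-bis(methoxymethoxy)-3-(2-methylbut-3-en-2-yl)benzaldehyde F3. Ramirez dibromo-olefination (CBr4, PPh3, Et3N, CH2Cl2, 0 °C) should give 2-(2,2-dibromoethenyl)-3,5-bis(methoxymethoxy)-6-(2-methylbut-3-en-2-yl)phenol F4. Copper-catalysed intramolecular C–O coupling (CuI, K3PO4, THF, 80 °C) should give 2-bromo-4,6-bis(methoxymethoxy)-7-(2-methylbut-3-en-2-yl)-1-benzofuran F5. In parallel, Miyaura borylation of 8 (B2pin2, Pd(dppf)Cl2, KOAc, dioxane, 90 °C) should give 2-[7-(methoxymethoxy)-2,2-dimethyl-3,4-dihydro-2H-chromen-5-yl]-4,4,5,5-tetramethyl-1,3,2-dioxaborolane F6. Suzuki–Miyaura coupling of F5 with F6 (Pd(PPh3)4, K2CO3, dioxane/H2O, 90 °C) should give 15.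

Step 12. Under protic acid, the freed 6-OH may add to the double bond of the neighbouring 1,1-dimethylallyl group, closing a dihydrofuran, before all three acetals are cleaved. The fallback sets out from 15 and returns at 16 without any Brønsted acid. TMSOTf with 2,2'-bipyridyl (MeCN, 0 °C to rt) should exchange each aryl MOM ether for a silyl ether, giving {[2-(2,2-dimethyl-7-trimethylsilyloxy-3,4-dihydro-2H-chromen-5-yl)-7-(2-methylbut-3-en-2-yl)-1-benzofuran-4,6-diyl]bis(oxy)}bis(trimethylsilane) F7. Stirring F7 with water or K2CO3/MeOH at rt should release 16.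

**Further compounds**

F1 | step 6 | rac-3-bromo-2-(1-hydroxy-3-methylbut-2-en-1-yl)-5-(methoxymethoxy)phenol | COCOc1cc(O)c(C(O)C=C(C)C)c(Br)c1
F2 | step 6 | 5-bromo-7-(methoxymethoxy)-2,2-dimethyl-2H-chromene | COCOc1cc(Br)c2C=CC(C)(C)Oc2c1
F3 | step 11 | 2-hydroxy-4,6-bis(methoxymethoxy)-3-(2-methylbut-3-en-2-yl)benzaldehyde | C=CC(C)(C)c1c(O)c(C=O)c(OCOC)cc1OCOC
F4 | step 11 | 2-(2,2-dibromoethenyl)-3,5-bis(methoxymethoxy)-6-(2-methylbut-3-en-2-yl)phenol | C=CC(C)(C)c1c(O)c(C=C(Br)Br)c(OCOC)cc1OCOC
F5 | step 11 | 2-bromo-4,6-bis(methoxymethoxy)-7-(2-methylbut-3-en-2-yl)-1-benzofuran | C=CC(C)(C)c1c(OCOC)cc(OCOC)c2cc(Br)oc12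
F6 | step 11 | 2-[7-(methoxymethoxy)-2,2-dimethyl-3,4-dihydro-2H-chromen-5-yl]-4,4,5,5-tetramethyl-1,3,2-dioxaborolane | COCOc1cc(B2OC(C)(C)C(C)(C)O2)c2CCC(C)(C)Oc2c1
F7 | step 12 | {[2-(2,2-dimethyl-7-trimethylsilyloxy-3,4-dihydro-2H-chromen-5-yl)-7-(2-methylbut-3-en-2-yl)-1-benzofuran-4,6-diyl]bis(oxy)}bis(trimethylsilane) | C=CC(C)(C)c1c(O[Si](C)(C)C)cc(O[Si](C)(C)C)c2cc(-c3cc(O[Si](C)(C)C)cc4OC(C)(C)CCc34)oc12
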